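**Plan**

1. Retrosynthesis: cut first the aryl bond C4 (unit U)–C5' (unit L), giving a C4 cation of unit U, latent in a cis-pterocarpan, and ring B of a 7-O-pivaloyl (R)-vestitol. Then cut, in each unit, the C2–C3 bond of the pyran ring at the isoflavanone level, then the C3–C1' bond, back to one common ring-A methyl ketone and two bromoarenes.
2. Enabling feature: with C4 as a ketone, C3 of unit L is the enol carbon of a deoxybenzoin (benzylic to ring B), and C2 is a lone carbon on the ring-A oxygen O1. A formaldehyde O,S-acetal on O1 therefore puts an oxocarbenium carbon (C2) in a 1,6-relation to C3.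
3. Forward order: ketone α-arylation brings in ring B; the pyranone ring is closed by C2–C3 (unit L in step 5, unit U in step 10); reduction; unit U closes its furan ring (pterocarpan) while unit L loses its C4 oxygen; Friedel–Crafts union; ester cleavage.
4. Stereochemistry: both C3 centres (3R) come from transfer hydrogenation with dynamic kinetic resolution of the epimerisable isoflavanones. C4 of unit U (S, 3,4-trans) comes from anti attack of the arene on the C4 cation next to the fixed 3R centre.
5. Helpers: the C4 carbonyl (makes C3 nucleophilic and epimerisable; hydrogenolysed in unit L, leaving group in unit U), the pterocarpan furan ring (masks 2'-OH and the C4 cation of unit U), and two pivalates (silence both rings A in the union).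

Key step: step 5

Remark: isoflavan numbering is used for both halves (O1, C2, C3, C4, ring A fused, ring B on C3 with primed locants); unit U is the 4-arylisoflavan with the 4',5'-dimethoxy ring B (3R,4S, 3,4-trans), unit L the vestitol-type isoflavan (3R).

**Route**

Step 1
Reactants: 1 2,4-dihydroxyacetophenone
Product: 2 4-acetyl-3-hydroxyphenyl pivalate
Conditions: PivCl (1.05 equiv), Et3N (1.1 equiv), CH2Cl2, 0 °C
Reagents that add atoms: pivaloyl chloride, CC(C)(C)C(Cl)=O
Why: Selective O-acylation, because the 2-OH is held in a hydrogen bond to the acetyl carbonyl so that only the 4-OH should react, and the pivalate later switches off ring A as a Friedel–Crafts nucleophile.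

Step 2
Reactants: 2 4-acetyl-3-hydroxyphenyl pivalate
Product: 3 4-acetyl-3-[(methylsulfanyl)methoxy]phenyl pivalate
Conditions: NaH (1.05 equiv), DMF, 0 °C; then ClCH2SMe (1.2 equiv), NaI (0.1 equiv), 0 °C to rt
Reagents that add atoms: chloromethyl methyl sulfide, CSCCl
Why: Williamson O-alkylation of the phenoxide installs the formaldehyde O,S-acetal (MTM ether) that carries the future C2 and is inert to the enolate chemistry of the next step.

Step 3
Reactants: 4 2-bromo-5-methoxyphenol
Product: 5 2-(benzyloxy)-1-bromo-4-methoxybenzene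
Conditions: BnBr (1.1 equiv), K2CO3, DMF, rt
Reagents that add atoms: benzyl bromide, BrCc1ccccc1
Why: Williamson etherification protects the future 2'-OH as a benzyl ether that survives base, Lewis acid and transfer hydrogenation.

Step 4
Reactants: 3 4-acetyl-3-[(methylsulfanyl)methoxy]phenyl pivalate and 5 2-(benzyloxy)-1-bromo-4-methoxybenzene
Product: 6 4-{[2-(benzyloxy)-4-methoxyphenyl]acetyl}-3-[(methylsulfanyl)methoxy]phenyl pivalate (deoxybenzoin of unit L)
Conditions: Pd(OAc)2 (2 mol%), XPhos (4 mol%), K3PO4 (2.3 equiv), toluene, 90 °C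
Reagents that add atoms: none
Why: Palladium-catalysed α-arylation of the methyl ketone enolate forms the C3–C1' bond, the weak phosphate base sparing the pivalate and the bulky biaryl phosphine favouring monoarylation with the ortho-alkoxy bromide.

Step 5
Reactants: 6 4-{[2-(benzyloxy)-4-methoxyphenyl]acetyl}-3-[(methylsulfanyl)methoxy]phenyl pivalate
Product: 9 rac-3-[2-(benzyloxy)-4-methoxyphenyl]-4-oxochroman-7-yl pivalate (isoflavanone of unit L), via dimethylsulfonium triflate 7 (not isolated), via cyclic enol acetal 8 (not isolated)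
Conditions: MeOTf (1.1 equiv), 2,6-di-tert-butyl-4-methylpyridine (1.5 equiv), CH2Cl2, 0 °C to rt; then TMSOTf (0.2 equiv), −40 to 0 °C
Reagents that add atoms: none
Why: S-Methylation turns the O,S-acetal into a sulfonium leaving group (the activation used for thioglycosides), Me2S leaves with participation of the ortho acyl oxygen and deprotonation gives the enol acetal 8 as an E/Z mixture; TMSOTf then re-ionises the O–CH2–O unit into an aryloxycarbenium ion at C2 tethered to a silyl enol ether whose nucleophilic carbon is C3, and C–C bond formation with loss of the silyl group gives the ketone. The closest known reaction type is the Petasis–Ferrier rearrangement of cyclic enol acetals to pyranones, that is, an intramolecular Mukaiyama-type alkylation by an oxocarbenium ion. The pyranone ring is closed by a 6-(enolendo)-endo-trig attack of C3 on C2=O1+, both reacting π-bonds lying inside the new six-membered ring. The new stereocentre C3 is formed without control and needs none, because as an α-aryl ketone it epimerises and is fixed only in step 6. The step needs C- over O-alkylation of the ambident enol: O-closure is reversible under the Lewis acid, whereas C-closure gives a C–C bond and a conjugated aryl ketone and is not reversed, so both geometric isomers of 8 should funnel to 9. Alkylation of an arene by C2 is not expected, since ring B could be reached only through an eight-membered ring and ring A is deactivated by the pivalate.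

Step 6
Reactants: 9 rac-3-[2-(benzyloxy)-4-methoxyphenyl]-4-oxochroman-7-yl pivalate
Product: 10 (3R,4R)-3-[2-(benzyloxy)-4-methoxyphenyl]-4-hydroxychroman-7-yl pivalate (3,4-cis)
Conditions: RuCl[(R,R)-TsDPEN](p-cymene) (2 mol%), HCO2H/Et3N (5:2), EtOAc, 40 °C
Reagents that add atoms: none
Why: Noyori–Ikariya asymmetric transfer hydrogenation with dynamic kinetic resolution, in which C3 epimerises through the enol under the amine while the (R,R) catalyst reduces the 3R ketone to the 4R carbinol (acetophenone model, hydride anti to the 3-aryl group), so that both enantiomers of 9 should converge on the cis-(3R,4R) alcohol.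

Step 7
Reactants: 10 (3R,4R)-3-[2-(benzyloxy)-4-methoxyphenyl]-4-hydroxychroman-7-yl pivalate
Product: 11 (3R)-3-(2-hydroxy-4-methoxyphenyl)chroman-7-yl pivalate (7-O-pivaloyl (R)-vestitol)
Conditions: H2 (3 bar), 10% Pd/C, EtOH/AcOH (5:1), rt
Reagents that add atoms: none
Why: Catalytic hydrogenolysis should cleave both the benzyl ether and the benzylic C4–OH (activated by the ortho ring oxygen and the acid) without touching C3, leaving ring B as the free phenol while ring A stays acylated.

Step 8
Reactants: 12 2-bromo-4,5-dimethoxyphenol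
Product: 13 1-(benzyloxy)-2-bromo-4,5-dimethoxybenzene
Conditions: BnBr (1.1 equiv), K2CO3, DMF, rt
Reagents that add atoms: benzyl bromide, BrCc1ccccc1
Why: Williamson etherification, as in step 3.

Step 9
Reactants: 3 4-acetyl-3-[(methylsulfanyl)methoxy]phenyl pivalate and 13 1-(benzyloxy)-2-bromo-4,5-dimethoxybenzene
Product: 14 4-{[2-(benzyloxy)-4,5-dimethoxyphenyl]acetyl}-3-[(methylsulfanyl)methoxy]phenyl pivalate (deoxybenzoin of unit U)
Conditions: Pd(OAc)2 (2 mol%), XPhos (4 mol%), K3PO4 (2.3 equiv), toluene, 90 °C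
Reagents that add atoms: none
Why: Palladium-catalysed ketone α-arylation, as in step 4, from the common ketone 3.

Step 10
Reactants: 14 4-{[2-(benzyloxy)-4,5-dimethoxyphenyl]acetyl}-3-[(methylsulfanyl)methoxy]phenyl pivalate
Product: 17 rac-3-[2-(benzyloxy)-4,5-dimethoxyphenyl]-4-oxochroman-7-yl pivalate (isoflavanone of unit U), via dimethylsulfonium triflate 15 (not isolated), via cyclic enol acetal 16 (not isolated)
Conditions: MeOTf (1.1 equiv), 2,6-di-tert-butyl-4-methylpyridine (1.5 equiv), CH2Cl2, 0 °C to rt; then TMSOTf (0.2 equiv), −40 to 0 °C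
Reagents that add atoms: none
Why: The same sulfonium activation and Petasis–Ferrier-type O-to-C rearrangement as in step 5 closes the pyranone ring of unit U, again giving an epimerisable C3.

Step 11
Reactants: 17 rac-3-[2-(benzyloxy)-4,5-dimethoxyphenyl]-4-oxochroman-7-yl pivalate
Product: 18 (3R,4R)-3-[2-(benzyloxy)-4,5-dimethoxyphenyl]-4-hydroxychroman-7-yl pivalate (3,4-cis)
Conditions: RuCl[(R,R)-TsDPEN](p-cymene) (2 mol%), HCO2H/Et3N (5:2), EtOAc, 40 °C
Reagents that add atoms: none
Why: Noyori–Ikariya transfer hydrogenation with dynamic kinetic resolution, as in step 6, should set 3R and 4R together.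

Step 12
Reactants: 18 (3R,4R)-3-[2-(benzyloxy)-4,5-dimethoxyphenyl]-4-hydroxychroman-7-yl pivalate
Product: 20 (6aR,11aR)-8,9-dimethoxy-6a,11a-dihydro-6H-benzofuro[3,2-c]chromen-3-yl pivalate (pterocarpan of unit U), via debenzylated diol 19 (not isolated)
Conditions: H2 (1 bar), 10% Pd/C, EtOAc, rt, stopped after one equivalent of H2; filtration; then p-TsOH·H2O (10 mol%), 4 Å MS, CH2Cl2, 0 °C to rt
Reagents that add atoms: none
Why: Neutral hydrogenolysis should remove the benzyl ether faster than the unprotonated C4–OH, and acid then ionises C4 so that the 2'-OH, held on the face of the 3-aryl group, closes the furan ring by SN1 cycloetherification to the cis-fused pterocarpan with retention at C4.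

Step 13
Reactants: 20 (6aR,11aR)-8,9-dimethoxy-6a,11a-dihydro-6H-benzofuro[3,2-c]chromen-3-yl pivalate and 11 (3R)-3-(2-hydroxy-4-methoxyphenyl)chroman-7-yl pivalate
Product: 21 (3R,4S)-3-(2-hydroxy-4,5-dimethoxyphenyl)-4-{4-hydroxy-2-methoxy-5-[(3R)-7-(pivaloyloxy)chroman-3-yl]phenyl}chroman-7-yl pivalate
Conditions: 11 (2 equiv), TfOH (5 mol%), HFIP/CH2Cl2 (1:3), −20 to 0 °C, 20 added slowly
Reagents that add atoms: none
Why: Friedel–Crafts alkylation in which acid re-opens the benzylic C11a–O bond of 20 to the O1-stabilised C4 cation, which should be taken by C5' of 11 (para to the free 2'-OH and ortho to OMe, the only strongly activated free position since both rings A are pivalates) from the face anti to the 3-aryl group, giving the 3,4-trans (4S) product and freeing the 2'-OH of unit U.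

Step 14
Reactants: 21 (3R,4S)-3-(2-hydroxy-4,5-dimethoxyphenyl)-4-{4-hydroxy-2-methoxy-5-[(3R)-7-(pivaloyloxy)chroman-3-yl]phenyl}chroman-7-yl pivalate
Product: 22 (3R,4S)-3-(2-hydroxy-4,5-dimethoxyphenyl)-4-{4-hydroxy-5-[(3R)-7-hydroxychroman-3-yl]-2-methoxyphenyl}chroman-7-ol (target)
Conditions: K2CO3 (0.5 equiv), degassed MeOH/THF, 0 °C to rt, under Ar; AcOH quench
Reagents that add atoms: none
Why: Base-catalysed transesterification with methanol removes both aryl pivalates under conditions that should leave the three non-acidic stereocentres and the electron-rich phenols untouched.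

**Compound list**

1 | 2,4-dihydroxyacetophenone | CC(=O)c1ccc(O)cc1O | starting material
2 | 4-acetyl-3-hydroxyphenyl pivalate | CC(=O)c1ccc(OC(=O)C(C)(C)C)cc1O | intermediate
3 | 4-acetyl-3-[(methylsulfanyl)methoxy]phenyl pivalate | CSCOc1cc(OC(=O)C(C)(C)C)ccc1C(C)=O | intermediate
4 | 2-bromo-5-methoxyphenol | COc1ccc(Br)c(O)c1 | starting material
5 | 2-(benzyloxy)-1-bromo-4-methoxybenzene | COc1ccc(Br)c(OCc2ccccc2)c1 | intermediate
6 | 4-{[2-(benzyloxy)-4-methoxyphenyl]acetyl}-3-[(methylsulfanyl)methoxy]phenyl pivalate | CSCOc1cc(OC(=O)C(C)(C)C)ccc1C(=O)Cc1ccc(OC)cc1OCc1ccccc1 | intermediate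
7 | {[2-{[2-(benzyloxy)-4-methoxyphenyl]acetyl}-5-(pivaloyloxy)phenoxy]methyl}dimethylsulfonium triflate | C[S+](C)COc1cc(OC(=O)C(C)(C)C)ccc1C(=O)Cc1ccc(OC)cc1OCc1ccccc1.[O-]S(=O)(=O)C(F)(F)F | intermediate
8 | 4-[2-(benzyloxy)-4-methoxybenzylidene]-4H-1,3-benzodioxin-7-yl pivalate (alkene geometry not controlled) | CC(C)(C)C(=O)Oc1ccc2c(c1)OCOC2=Cc1ccc(OC)cc1OCc1ccccc1 | intermediate
9 | rac-3-[2-(benzyloxy)-4-methoxyphenyl]-4-oxochroman-7-yl pivalate | COc1ccc(c(OCc2ccccc2)c1)C1COc2cc(OC(=O)C(C)(C)C)ccc2C1=O | intermediate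
10 | (3R,4R)-3-[2-(benzyloxy)-4-methoxyphenyl]-4-hydroxychroman-7-yl pivalate | COc1ccc(c(OCc2ccccc2)c1)[C@@H]1COc2cc(OC(=O)C(C)(C)C)ccc2[C@@H]1O | intermediate
11 | (3R)-3-(2-hydroxy-4-methoxyphenyl)chroman-7-yl pivalate | COc1ccc(c(O)c1)[C@@H]1COc2cc(OC(=O)C(C)(C)C)ccc2C1 | intermediate
12 | 2-bromo-4,5-dimethoxyphenol | COc1cc(O)c(Br)cc1OC | starting material
13 | 1-(benzyloxy)-2-bromo-4,5-dimethoxybenzene | COc1cc(OCc2ccccc2)c(Br)cc1OC | intermediate
14 | 4-{[2-(benzyloxy)-4,5-dimethoxyphenyl]acetyl}-3-[(methylsulfanyl)methoxy]phenyl pivalate | CSCOc1cc(OC(=O)C(C)(C)C)ccc1C(=O)Cc1cc(OC)c(OC)cc1OCc1ccccc1 | intermediate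
15 | {[2-{[2-(benzyloxy)-4,5-dimethoxyphenyl]acetyl}-5-(pivaloyloxy)phenoxy]methyl}dimethylsulfonium triflate | C[S+](C)COc1cc(OC(=O)C(C)(C)C)ccc1C(=O)Cc1cc(OC)c(OC)cc1OCc1ccccc1.[O-]S(=O)(=O)C(F)(F)F | intermediate
16 | 4-[2-(benzyloxy)-4,5-dimethoxybenzylidene]-4H-1,3-benzodioxin-7-yl pivalate (alkene geometry not controlled) | CC(C)(C)C(=O)Oc1ccc2c(c1)OCOC2=Cc1cc(OC)c(OC)cc1OCc1ccccc1 | intermediate
17 | rac-3-[2-(benzyloxy)-4,5-dimethoxyphenyl]-4-oxochroman-7-yl pivalate | COc1cc(OCc2ccccc2)c(cc1OC)C1COc2cc(OC(=O)C(C)(C)C)ccc2C1=O | intermediate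
18 | (3R,4R)-3-[2-(benzyloxy)-4,5-dimethoxyphenyl]-4-hydroxychroman-7-yl pivalate | COc1cc(OCc2ccccc2)c(cc1OC)[C@@H]1COc2cc(OC(=O)C(C)(C)C)ccc2[C@@H]1O | intermediate
19 | (3R,4R)-4-hydroxy-3-(2-hydroxy-4,5-dimethoxyphenyl)chroman-7-yl pivalate | COc1cc(O)c(cc1OC)[C@@H]1COc2cc(OC(=O)C(C)(C)C)ccc2[C@@H]1O | intermediate
20 | (6aR,11aR)-8,9-dimethoxy-6a,11a-dihydro-6H-benzofuro[3,2-c]chromen-3-yl pivalate | COc1cc2c(cc1OC)[C@@H]1COc3cc(OC(=O)C(C)(C)C)ccc3[C@@H]1O2 | intermediate
21 | (3R,4S)-3-(2-hydroxy-4,5-dimethoxyphenyl)-4-{4-hydroxy-2-methoxy-5-[(3R)-7-(pivaloyloxy)chroman-3-yl]phenyl}chroman-7-yl pivalate | COc1cc(O)c([C@@H]2COc3cc(OC(=O)C(C)(C)C)ccc3[C@H]2c2cc([C@@H]3COc4cc(OC(=O)C(C)(C)C)ccc4C3)c(O)cc2OC)cc1OC | intermediate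
22 | (3R,4S)-3-(2-hydroxy-4,5-dimethoxyphenyl)-4-{4-hydroxy-5-[(3R)-7-hydroxychroman-3-yl]-2-methoxyphenyl}chroman-7-ol | COc1cc(O)c([C@@H]2COc3cc(O)ccc3[C@H]2c2cc([C@@H]3COc4cc(O)ccc4C3)c(O)cc2OC)cc1OC | target

**Count and risks**

Total step count: 14. Longest linear sequence: 8 steps (1, 2, 4, 5, 6, 7, 13, 14; the unit-U branch 1, 2, 9, 10, 11, 12, 13, 14 is equally long).

Steps most likely to fail:

Step 5 (and its twin, step 10). The carbenium carbon may be captured only at the enol oxygen without onward O-to-C migration, or methylation and alkylation may stray to the electron-rich ring B. The fallback sets out from 6 and closes the ring through the other bond. The MTM ether is hydrolysed (MeI, NaHCO3, aqueous acetone) to the free phenol 4-{[2-(benzyloxy)-4-methoxyphenyl]acetyl}-3-hydroxyphenyl pivalate F1. α-Methylenation (paraformaldehyde, diisopropylammonium trifluoroacetate, THF, reflux) gives the α-methylene ketone 4-{2-[2-(benzyloxy)-4-methoxyphenyl]acryloyl}-3-hydroxyphenyl pivalate F2. This closes by 6-endo oxa-Michael addition of the phenol (O1–C2 bond) on brief exposure to K2CO3 in acetone and comes back to the route at 9.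

Step 13. After ionisation, loss of the C3 proton (elimination and reprotonation) may erase the 3R centre faster than arylation, and arylation may spread over other ring positions or over a second molecule of the electrophile. The fallback sets out from 18 and 11 and uses a discrete leaving group at low temperature with the 2'-oxygen still blocked. Acetylation of 18 (Ac2O, pyridine, DMAP) gives (3R,4R)-4-acetoxy-3-[2-(benzyloxy)-4,5-dimethoxyphenyl]chroman-7-yl pivalate F3. This is coupled with 11 (2 equiv) under TMSOTf (0.2 equiv) in CH2Cl2 at −78 °C to give (3R,4S)-3-[2-(benzyloxy)-4,5-dimethoxyphenyl]-4-{4-hydroxy-2-methoxy-5-[(3R)-7-(pivaloyloxy)chroman-3-yl]phenyl}chroman-7-yl pivalate F4. Hydrogenolysis (H2, 10% Pd/C, EtOAc) then removes the benzyl group and comes back to the route at 21.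

Step 6 (and its twin, step 11). Reduction may outrun epimerisation at C3, so that the dynamic resolution is incomplete and both the enantiomeric purity and the cis selectivity erode. The fallback sets out from 9 and moves the stereo-defining event to an alkene hydrogenation. Reduction (NaBH4, CeCl3, THF/EtOH, 0 °C) gives rac-3-[2-(benzyloxy)-4-methoxyphenyl]-4-hydroxychroman-7-yl pivalate F5 as a cis/trans mixture. Dehydration (p-TsOH, toluene, 60 °C) gives the isoflav-3-ene 3-[2-(benzyloxy)-4-methoxyphenyl]-2H-chromen-7-yl pivalate F6. Asymmetric hydrogenation with [Ir(cod)(tBu-PHOX)]BArF (H2, 50 bar, CH2Cl2; ligand hand chosen to deliver 3R) gives (3R)-3-[2-(benzyloxy)-4-methoxyphenyl]chroman-7-yl pivalate F7. Debenzylation (H2, 10% Pd/C, EtOAc) comes back to the route at 11.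

**Further compounds**

F1 | step 5 | 4-{[2-(benzyloxy)-4-methoxyphenyl]acetyl}-3-hydroxyphenyl pivalate | CC(C)(C)C(=O)Oc1ccc(C(=O)Cc2ccc(OC)cc2OCc2ccccc2)c(O)c1
F2 | step 5 | 4-{2-[2-(benzyloxy)-4-methoxyphenyl]acryloyl}-3-hydroxyphenyl pivalate | C=C(C(=O)c1ccc(OC(=O)C(C)(C)C)cc1O)c1ccc(OC)cc1OCc1ccccc1
F3 | step 13 | (3R,4R)-4-acetoxy-3-[2-(benzyloxy)-4,5-dimethoxyphenyl]chroman-7-yl pivalate | COc1cc(OCc2ccccc2)c(cc1OC)[C@@H]1COc2cc(OC(=O)C(C)(C)C)ccc2[C@@H]1OC(C)=O
F4 | step 13 | (3R,4S)-3-[2-(benzyloxy)-4,5-dimethoxyphenyl]-4-{4-hydroxy-2-methoxy-5-[(3R)-7-(pivaloyloxy)chroman-3-yl]phenyl}chroman-7-yl pivalate | COc1cc(OCc2ccccc2)c(cc1OC)[C@@H]1COc2cc(OC(=O)C(C)(C)C)ccc2[C@H]1c1cc([C@@H]2COc3cc(OC(=O)C(C)(C)C)ccc3C2)c(O)cc1OC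
F5 | step 6 | rac-3-[2-(benzyloxy)-4-methoxyphenyl]-4-hydroxychroman-7-yl pivalate (cis/trans mixture) | COc1ccc(c(OCc2ccccc2)c1)C1COc2cc(OC(=O)C(C)(C)C)ccc2C1O
F6 | step 6 | 3-[2-(benzyloxy)-4-methoxyphenyl]-2H-chromen-7-yl pivalate | COc1ccc(c(OCc2ccccc2)c1)C1=Cc2ccc(OC(=O)C(C)(C)C)cc2OC1
F7 | step 6 | (3R)-3-[2-(benzyloxy)-4-methoxyphenyl]chroman-7-yl pivalate | COc1ccc(c(OCc2ccccc2)c1)[C@@H]1COc2cc(OC(=O)C(C)(C)C)ccc2C1
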